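The data were computed on assumed constants, noise included.

The ratio of product to the rest of the charge is 0.649 on Sunday's plateau and 1.55 on Thursday's, and that is the ground of your hunch that heat pays. You want a quick number for the four flasks, so here is mine.

| flask | starting material | partner | temperature | remark | time |
|---|---|---|---|---|---|
| Sunday's | 0.070 M | 1.1 equiv | 28 °C | run made earlier |  |
| Thursday's | 0.11 M | 1.1 equiv | 77 °C | run made earlier |  |
| green | 0.050 M | 1.10 equiv | 95 °C |  | 8.0 h |
| teal | 0.050 M | 1.10 equiv | 35 °C |  | 8.0 h |
| red | 0.050 M | 1.10 equiv | 5 °C |  | 8.0 h |
| violet | 0.050 M | 1.10 equiv | 65 °C |  | 8.0 h |

- Sunday's (time / h: product / %, starting material / %): 20.0: 39.5, 0; 40.0: 39.0, 0; 72.0: 40.0, 0; 120: 39.0, 0; 240: 39.2, 0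
- Thursday's (time / h: product / %, starting material / %): 4.00: 61.0, 0; 8.00: 60.5, 0; 12.0: 61.3, 0.1; 15.0: 60.3, 0.4; 20.0: 60.7, 0

(standard deviation of a reading: 0.5 percentage points)

- the numbers in the tables scatter by 0.5 percentage points (one standard deviation)

1. the best flask by amount of product, in percent of the starting material charged; "all alike" if 1.5 percentage points covers them all (green / teal / red / violet / all alike)
2. amount of product at the end, in percent of the starting material charged, green
3. amount of product at the end, in percent of the starting material charged, teal
4. amount of product at the end, in percent of the starting material charged, red
5. amount of product at the end, in percent of the starting material charged, violet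

Both runs show starting material at or near zero and product flat, at 39.3% and 60.8% on average. A flat line can be a finished race between two paths, or a balance in which product falls apart as fast as it forms, and these readings do not separate the two. I commit to the balance (thermodynamic control, in the usual term), and then Thursday's charge of 0.11 M against Sunday's 0.070 M counts as well as the heat.

Thursday's 28.6 /M and Sunday's 13.1 /M are each the balance quotient, that is, the product fraction divided by the fraction of the charge not in product, by the partner not in product in fractions of the starting charge, and by the molar charge. That remainder of the charge is not starting material, which reads at or near zero, so I take it to be an unseen form that stands in balance with product. The two give a heat of 13.9 kJ/mol, so the quotient becomes 36.1 /M at green's 95 °C and 8.27 /M at red's 5 °C.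

Solving for the product fraction at 0.050 M gives ceilings of 51.4% for green, 44.2% for violet, 35.6% for teal and 25.8% for red. Green is my best flask, though it lands below Thursday's plateau. Thursday's first reading at 4.00 h finds no starting material, so I expect green, hotter and given 8.0 h, to reach its ceiling. The runs give me no rate for violet or teal, so that these two reach their ceilings in 8.0 h is my assumption. Red is colder than both runs, and I have no rate for it, so I say only that red stays under its ceiling.

The forecast is higher for green, at 66%, with 55% for violet, 41% for teal, 20% for red and green as the best, holding that “The plateau reflects a branching ratio against a competing side path”.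

Green gives 51.6%, violet 44.4%, teal 35.8% and red 3.13%.

    starting material → open intermediate (k = 0.0330 /min, Ea = 103 kJ/mol)
    partner → second intermediate (k = 0.0670 /min, Ea = 80.0 kJ/mol)
    open intermediate + second intermediate ⇌ product (K = 15.0 /M, k = 0.800 /M/min, Ea = 60.0 kJ/mol, ΔH = 14.0 kJ/mol)
    (constants at 35 °C)

Green's remainder stands as open intermediate, 48.4% of the charge, beside second intermediate at 0.0292 M, and green left until 80.0 h still gives 51.6%. My green quotient times those two gives 51.0%. Red keeps 81.3% of its starting material at 8.00 h. Left until 80.0 h, red holds open intermediate at 64.3% and second intermediate at 0.0435 M, where my red quotient gives 23.1% and the flask stands at 23.1%.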